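**Strategy.** Everything rests on cutting the C8–C9 bond of ring B as the retron of a Claisen rearrangement: the γ,δ-unsaturated ketone C10(=O)–C9–C8–C7=C6 that ties the cyclohexanone (ring B) to the C4–C7 diene of ring A. The precursor is a bridged 2-oxabicyclo[3.3.1]nonene in which oxygen links C6 to C10 as a Z-ethylidene enol ether and C7 carries an exocyclic methylene. On heating, one boat [3,3] shift should close ring B, unveil the C10 ketone, complete the ring A diene and fix C9, so that the all-cis H9/H11/H12 array (a boat-shaped ring B) arises under kinetic control. The precursor derives from a Diels–Alder adduct of a chiral dihydropyranone.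

Key step: step 15

Remark: carbons are numbered C1–C20 along the chain of the target (C1 acetyl CH3, C2 ketone, C3 CH2, C4–C7 ring A diene with methyl on C5, C8 CH2, C9 CHMe, C10 ring ketone, C11 CHMe, C12 ring-fusion CH, C13 CH bearing the side chain, C14=C15(Me), C16/C17 epoxide, C18=C19, C20 CO2H); TBS = tert-butyldimethylsilyl, Piv = pivaloyl; the carbinol centres at C2 (from 1) and C10 (step 18) are assumed as drawn and are erased in step 23.

Step 1
Reactants: 1 (S)-pent-4-en-2-ol
Product: 2 (3E,6S)-6-hydroxy-3-methylhept-3-en-2-one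
Conditions: 3-methylbut-3-en-2-one (4 equiv), second-generation Hoveyda–Grubbs catalyst (5 mol%), CH2Cl2, 40 °C
Reagents that add atoms: 3-methylbut-3-en-2-one, CC(=O)C(C)=C
Why: Cross-metathesis of a terminal alkene with a 1,1-disubstituted enone should give the E-trisubstituted enone with loss of ethylene, leaving the carbinol centre untouched.

Step 2
Reactants: 2 (3E,6S)-6-hydroxy-3-methylhept-3-en-2-one
Product: 3 (3E,6S)-2,6-bis(tert-butyldimethylsilyloxy)-3-methylhepta-1,3-diene
Conditions: TBSOTf (2.3 equiv), Et3N, CH2Cl2, −78 → 0 °C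
Reagents that add atoms: tert-butyldimethylsilyl triflate, C[Si](C)(OS(=O)(=O)C(F)(F)F)C(C)(C)C
Why: Silylation of the alcohol and soft enolisation of the methyl ketone (silyl enol ether formation at the CH3 side) should give the cross-conjugated 2-silyloxy diene.

Step 3
Reactants: 4 methyl (S)-3-hydroxy-2-methylpropanoate
Product: 5 methyl (S)-3-(tert-butyldimethylsilyloxy)-2-methylpropanoate
Conditions: TBSCl, imidazole, CH2Cl2, rt
Reagents that add atoms: tert-butyldimethylsilyl chloride, C[Si](C)(Cl)C(C)(C)C
Why: Standard silyl protection of the primary alcohol.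

Step 4
Reactants: 5 methyl (S)-3-(tert-butyldimethylsilyloxy)-2-methylpropanoate
Product: 6 (S)-3-(tert-butyldimethylsilyloxy)-2-methylpropanal
Conditions: iBu2AlH (1.05 equiv), CH2Cl2, −78 °C; aq. potassium sodium tartrate
Reagents that add atoms: none
Why: Partial hydride reduction of the ester stops at the tetrahedral aluminate at −78 °C and should release the aldehyde on work-up without touching the α-centre.

Step 5
Reactants: 6 (S)-3-(tert-butyldimethylsilyloxy)-2-methylpropanal
Product: 7 methyl (2Z,4R)-5-(tert-butyldimethylsilyloxy)-4-methylpent-2-enoate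
Conditions: methyl bis(2,2,2-trifluoroethyl)phosphonoacetate, KHMDS, 18-crown-6, THF, −78 °C
Reagents that add atoms: methyl bis(2,2,2-trifluoroethyl)phosphonoacetate, COC(=O)CP(=O)(OCC(F)(F)F)OCC(F)(F)F
Why: The Still–Gennari variant of the Horner–Wadsworth–Emmons reaction should give the Z-enoate needed for lactonisation.

Step 6
Reactants: 7 methyl (2Z,4R)-5-(tert-butyldimethylsilyloxy)-4-methylpent-2-enoate
Product: 9 (R)-5-methyl-5,6-dihydro-2H-pyran-2-one, via hydroxy Z-enoate 8 (not isolated)
Conditions: TsOH·H2O (cat.), MeOH, rt; then PhMe, 50 °C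
Reagents that add atoms: none
Why: Acid-catalysed desilylation frees the alcohol, which should lactonise at once onto the cis-disposed ester (transesterification).

Step 7
Reactants: 3 (3E,6S)-2,6-bis(tert-butyldimethylsilyloxy)-3-methylhepta-1,3-diene; 9 (R)-5-methyl-5,6-dihydro-2H-pyran-2-one
Product: 10 cis-fused lactone adduct (ring A as C5=C6 TBS enol ether)
Conditions: PhMe (1 M), BHT (cat.), 150 °C, sealed tube
Reagents that add atoms: none
Why: In this Diels–Alder reaction the 2-silyloxy group (para rule) and the terminal alkyl group (ortho rule) should direct C7 to the lactone β-carbon C12 and C4 to the α-carbon C13; the cyclic cis-dienophile gives cis H12/H13, and approach anti to the C11 methyl fixes C12 and C13 relative to C11 (the C4 centre is erased in step 10).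

Step 8
Reactants: 10 cis-fused lactone adduct
Product: 11 lactol (C14 hemiacetal, anomer mixture)
Conditions: iBu2AlH (1.1 equiv), CH2Cl2, −78 °C
Reagents that add atoms: none
Why: Partial reduction of a δ-lactone to the lactol; both silyl groups should tolerate the hydride.

Step 9
Reactants: 11 lactol
Product: 13 vinyl pivalate, via primary alcohol 12 (not isolated)
Conditions: Ph3PCH3Br, KHMDS, THF, 0 °C → rt; then PivCl, Et3N, DMAP (cat.), 0 °C
Reagents that add atoms: methyltriphenylphosphonium bromide, C[P+](c1ccccc1)(c1ccccc1)c1ccccc1.[Br-]; pivaloyl chloride, CC(C)(C)C(=O)Cl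
Why: Wittig methylenation of the open hydroxy-aldehyde form turns C14 into an inert vinyl group, and acylating the released C10 alkoxide in the same flask keeps it from adding to the enone made in step 11.

Step 10
Reactants: 13 vinyl pivalate
Product: 14 ring A enone (C6 ketone, C4=C5)
Conditions: Pd(OAc)2 (1.1 equiv), MeCN, 40 °C
Reagents that add atoms: none
Why: Saegusa–Ito oxidation: the palladium enolate formed from the silyl enol ether should undergo β-hydride elimination towards C4 to give the tetrasubstituted conjugated enone, removing the C4 stereocentre.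

Step 11
Reactants: 14 ring A enone
Product: 17 exo-methylene dienone, via Mannich base 15 (not isolated), via ammonium iodide 16 (not isolated)
Conditions: LiHMDS, THF, −78 °C; CH2=NMe2+ I−, −78 → 0 °C; MeI, CH2Cl2, rt; aq. NaHCO3
Reagents that add atoms: Eschenmoser's salt (dimethylmethylideneammonium iodide), C=[N+](C)C.[I-]
Why: Kinetic α′-deprotonation at C7, Mannich reaction, quaternisation and E1cB loss of trimethylamine should install the C7=C8 methylene (17 is used at once, since migration of this double bond into the ring would open a path to a phenol).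

Step 12
Reactants: 17 exo-methylene dienone
Product: 18 diol (C6–OH cis to the C12 side chain; C10–OH primary)
Conditions: iBu2AlH (4 equiv), CH2Cl2, −78 °C
Reagents that add atoms: none
Why: 1,2-Reduction of the cross-conjugated dienone should occur from the face opposite the two cis substituents at C12 and C13, placing the C6 hydroxyl cis to both, while the pivalate is cleaved reductively in the same operation.

Step 13
Reactants: 18 diol
Product: 20 bridged δ-lactone, via bridged lactol 19 (not isolated)
Conditions: TEMPO (20 mol%), PhI(OAc)2 (2.5 equiv), CH2Cl2, rt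
Reagents that add atoms: none
Why: Oxoammonium oxidation is fastest at the primary alcohol; the aldehyde should be trapped by the cis C6 hydroxyl as a lactol and oxidised on to the lactone (oxidative lactonisation) under conditions mild enough to keep C11.

Step 14
Reactants: 20 bridged δ-lactone
Product: 21 (Z)-ethylidene enol ether
Conditions: CH3CHBr2, TiCl4, Zn, TMEDA, PbCl2 (cat.), THF, 0 °C → rt; filtration through basic alumina
Reagents that add atoms: 1,1-dibromoethane, CC(Br)Br
Why: Takai–Utimoto alkylidenation of the ester carbonyl should give the Z enol ether (methyl cis to the ring oxygen), the lactone being the only carbonyl group present.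

Step 15
Reactants: 21 (Z)-ethylidene enol ether
Product: 22 bicyclic dienyl ketone (rings A and B of the target)
Conditions: mesitylene (0.01 M, degassed), BHT (cat.), 180 °C, sealed base-washed tube
Reagents that add atoms: none
Why: Heating should trigger a concerted suprafacial [3,3] sigmatropic (Claisen) shift across C9=C10–O–C6–C7=C8, in which the doubly allylic O–C6 bond breaks while C8–C9 forms, giving the C10 ketone and the C6=C7 alkene in conjugation with C4=C5. The closest known reaction type is the Claisen rearrangement of lactone-derived 2-alkylidene oxacycles, run here through the boat transition state also followed by the [3,3] shift of 1,4-dimethylenecyclohexane. Ring B, the only ring closed, forms in a 6-endo sense at both π termini, the C10–C11–C12–C7 tether forcing a bicyclo[2.2.2]octane-like boat array. C9 is the only new stereocentre: the Z geometry of the enol ether (methyl cis to oxygen, hence pseudo-equatorial in the boat) together with the fixed C11 and C12 centres should give the all-cis H9/H11/H12 pattern without any enolisable intermediate. The step needs periselectivity for the CH2 terminus C8 over the C4 terminus of the other allyl unit, over the Cope mode that would break C11–C12, and over ionisation of the C6–O bond; the unhindered methylene (C4 would have to become quaternary), the gain of a carbonyl group and acid-free non-polar conditions should secure it.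

Step 16
Reactants: 22 bicyclic dienyl ketone
Product: 23 (E)-enal
Conditions: methacrolein (10 equiv), second-generation Hoveyda–Grubbs catalyst (10 mol%), 1,4-benzoquinone (10 mol%), CH2Cl2, 40 °C
Reagents that add atoms: methacrolein, CC(=C)C=O
Why: Cross-metathesis of the terminal vinyl group with methacrolein should give the E-trisubstituted enal, the tri- and tetrasubstituted ring alkenes being inert and the neutral conditions sparing C9 and C11.

Step 17
Reactants: 23 (E)-enal
Product: 24 (E,E)-dienoate
Conditions: ethyl 2-(triphenylphosphoranylidene)propanoate, PhMe, 80 °C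
Reagents that add atoms: ethyl 2-(triphenylphosphoranylidene)propanoate, CCOC(=O)C(C)=P(c1ccccc1)(c1ccccc1)c1ccccc1
Why: The Wittig reaction of a stabilised ylide is E-selective, reacts with the aldehyde and not the ketone, and is too weakly basic to enolise C10.

Step 18
Reactants: 24 (E,E)-dienoate
Product: 25 dienol with C10 carbinol
Conditions: iBu2AlH (5 equiv), CH2Cl2, −78 °C
Reagents that add atoms: none
Why: Hydride reduction converts the ester into the allylic alcohol and, usefully, the C10 ketone into a carbinol (hydride expected anti to the C9/C11 methyls), which shields C9 and C11 from epimerisation in the basic steps that follow.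

Step 19
Reactants: 25 dienol with C10 carbinol
Product: 26 (16S,17S)-epoxy alcohol
Conditions: Ti(OiPr)4, L-(+)-diethyl tartrate, tBuOOH, 4 Å molecular sieves, CH2Cl2, −20 °C
Reagents that add atoms: tert-butyl hydroperoxide, CC(C)(C)OO
Why: Sharpless asymmetric epoxidation acts only on the allylic alcohol alkene; reagent control by L-(+)-tartrate should give the (2S,3S)-type epoxy alcohol, as for other (E)-2-methyl-3-substituted allylic alcohols, and the E geometry sets the trans epoxide.

Step 20
Reactants: 26 (16S,17S)-epoxy alcohol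
Product: 27 epoxy aldehyde
Conditions: TEMPO (10 mol%), PhI(OAc)2 (1.2 equiv), CH2Cl2, 0 °C → rt
Reagents that add atoms: none
Why: Oxoammonium oxidation should pick the primary alcohol over the hindered secondary C10 carbinol and leave the epoxide intact.

Step 21
Reactants: 27 epoxy aldehyde
Product: 28 epoxy dienoic acid (C2–OTBS, C10–OH)
Conditions: (EtO)2P(O)CH2CO2H, LiHMDS (3.3 equiv), THF, −78 → 0 °C; aq. NaH2PO4
Reagents that add atoms: diethylphosphonoacetic acid, CCOP(=O)(CC(=O)O)OCC
Why: Horner–Wadsworth–Emmons olefination with the phosphonoacetate dianion should give the E-acrylic acid directly; the aldehyde has no α-hydrogen and no ketone is present.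

Step 22
Reactants: 28 epoxy dienoic acid
Product: 29 dihydroxy acid
Conditions: Bu4NF, THF, 0 °C → rt; aq. NH4Cl
Reagents that add atoms: none
Why: Fluoride cleaves the secondary silyl ether at a stage where no base-sensitive ketone exists.

Step 23
Reactants: 29 dihydroxy acid
Product: 30 CNP0214881.1
Conditions: Dess–Martin periodinane (3 equiv), NaHCO3, CH2Cl2, 0 °C → rt
Reagents that add atoms: none
Why: Dess–Martin oxidation of both secondary alcohols under buffered, near-neutral conditions should unveil the C2 and C10 ketones last, so that neither the β,γ-unsaturated ketone nor the epimerisable C9/C11 centres meet acid or base.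

Compound list
1 | (S)-pent-4-en-2-ol | C[C@H](O)CC=C | starting material
2 | (3E,6S)-6-hydroxy-3-methylhept-3-en-2-one | C[C@H](O)C/C=C(\C)C(C)=O | intermediate
3 | (3E,6S)-2,6-bis(tert-butyldimethylsilyloxy)-3-methylhepta-1,3-diene | C[C@H](O[Si](C)(C)C(C)(C)C)C/C=C(\C)C(=C)O[Si](C)(C)C(C)(C)C | intermediate
4 | methyl (S)-3-hydroxy-2-methylpropanoate | C[C@@H](CO)C(=O)OC | starting material
5 | methyl (S)-3-(tert-butyldimethylsilyloxy)-2-methylpropanoate | C[C@@H](CO[Si](C)(C)C(C)(C)C)C(=O)OC | intermediate
6 | (S)-3-(tert-butyldimethylsilyloxy)-2-methylpropanal | C[C@@H](CO[Si](C)(C)C(C)(C)C)C=O | intermediate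
7 | methyl (2Z,4R)-5-(tert-butyldimethylsilyloxy)-4-methylpent-2-enoate | C[C@@H](CO[Si](C)(C)C(C)(C)C)/C=C\C(=O)OC | intermediate
8 | methyl (2Z,4R)-5-hydroxy-4-methylpent-2-enoate | C[C@@H](CO)/C=C\C(=O)OC | intermediate (not isolated)
9 | (R)-5-methyl-5,6-dihydro-2H-pyran-2-one | C[C@H]1COC(=O)C=C1 | intermediate
10 | cis-fused adduct, 4,7-dimethyl-6-(TBS-oxy)-8-[(S)-2-(TBS-oxy)propyl]-3,4,4a,5,8,8a-hexahydro-1H-isochromen-1-one; H12/H13 cis, C11 methyl trans to C7, H4 cis to H13 | C[C@H](O[Si](C)(C)C(C)(C)C)C[C@@H]1C(C)=C(O[Si](C)(C)C(C)(C)C)C[C@@H]2[C@@H](C)COC(=O)[C@H]12 | intermediate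
11 | lactol of 10 (C14 hemiacetal, anomer mixture) | C[C@H](O[Si](C)(C)C(C)(C)C)C[C@@H]1C(C)=C(O[Si](C)(C)C(C)(C)C)C[C@@H]2[C@@H](C)COC(O)[C@H]12 | intermediate
12 | ring A silyl enol ether with C13 vinyl and free C10 primary alcohol | C[C@H](O[Si](C)(C)C(C)(C)C)C[C@@H]1C(C)=C(O[Si](C)(C)C(C)(C)C)C[C@H]([C@@H](C)CO)[C@@H]1C=C | intermediate (not isolated)
13 | pivalate of 12 | C[C@H](O[Si](C)(C)C(C)(C)C)C[C@@H]1C(C)=C(O[Si](C)(C)C(C)(C)C)C[C@H]([C@@H](C)COC(=O)C(C)(C)C)[C@@H]1C=C | intermediate
14 | ring A enone (C6 ketone, C4=C5; C12 and C13 substituents cis) | C[C@H](O[Si](C)(C)C(C)(C)C)CC1=C(C)C(=O)C[C@H]([C@@H](C)COC(=O)C(C)(C)C)[C@@H]1C=C | intermediate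
15 | C7 dimethylaminomethyl ketone (Mannich base, C7 epimers) | C[C@H](O[Si](C)(C)C(C)(C)C)CC1=C(C)C(=O)C(CN(C)C)[C@H]([C@@H](C)COC(=O)C(C)(C)C)[C@@H]1C=C | intermediate (not isolated)
16 | trimethylammonium iodide of 15 | C[C@H](O[Si](C)(C)C(C)(C)C)CC1=C(C)C(=O)C(C[N+](C)(C)C)[C@H]([C@@H](C)COC(=O)C(C)(C)C)[C@@H]1C=C.[I-] | intermediate (not isolated)
17 | cross-conjugated dienone with C7=C8 exocyclic methylene | C[C@H](O[Si](C)(C)C(C)(C)C)CC1=C(C)C(=O)C(=C)[C@H]([C@@H](C)COC(=O)C(C)(C)C)[C@@H]1C=C | intermediate
18 | diol: C6 secondary allylic alcohol cis to the C12 side chain and to the C13 vinyl group, C10 primary alcohol | C[C@H](O[Si](C)(C)C(C)(C)C)CC1=C(C)[C@H](O)C(=C)[C@H]([C@@H](C)CO)[C@@H]1C=C | intermediate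
19 | bridged lactol (2-oxabicyclo[3.3.1]non-7-en-3-ol, anomer mixture) | C[C@H](O[Si](C)(C)C(C)(C)C)CC1=C(C)[C@@H]2OC(O)[C@H](C)[C@@H](C2=C)[C@@H]1C=C | intermediate (not isolated)
20 | bridged lactone, 4,8-dimethyl-9-methylidene-7-[(S)-2-(TBS-oxy)propyl]-6-vinyl-2-oxabicyclo[3.3.1]non-7-en-3-one; C11 methyl and C13 vinyl both syn to the lactone bridge | C[C@H](O[Si](C)(C)C(C)(C)C)CC1=C(C)[C@@H]2OC(=O)[C@H](C)[C@@H](C2=C)[C@@H]1C=C | intermediate
21 | (Z)-3-ethylidene analogue of 20 (enol ether, methyl cis to ring oxygen) | C[C@H](O[Si](C)(C)C(C)(C)C)CC1=C(C)[C@@H]2O/C(=C\C)[C@H](C)[C@@H](C2=C)[C@@H]1C=C | intermediate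
22 | 1,3,6-trimethyl-7-[(S)-2-(TBS-oxy)propyl]-8-vinyl-3,4,8,8a-tetrahydronaphthalen-2(1H)-one; C9, C11, C12, C13 as in the target | C[C@H](O[Si](C)(C)C(C)(C)C)CC1=C(C)C=C2C[C@H](C)C(=O)[C@H](C)[C@@H]2[C@@H]1C=C | intermediate
23 | (E)-2-methylpropenal side chain at C13 (C14=C15, C16 aldehyde) | C[C@H](O[Si](C)(C)C(C)(C)C)CC1=C(C)C=C2C[C@H](C)C(=O)[C@H](C)[C@@H]2[C@@H]1/C=C(\C)C=O | intermediate
24 | ethyl (2E,4E)-2,4-dimethylpenta-2,4-dienoate side chain at C13 | C[C@H](O[Si](C)(C)C(C)(C)C)CC1=C(C)C=C2C[C@H](C)C(=O)[C@H](C)[C@@H]2[C@@H]1/C=C(\C)/C=C(\C)C(=O)OCC | intermediate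
25 | (E,E)-dienol with C10 carbinol (OH cis to the C9 and C11 methyls) | C[C@H](O[Si](C)(C)C(C)(C)C)CC1=C(C)C=C2C[C@H](C)[C@H](O)[C@H](C)[C@@H]2[C@@H]1/C=C(\C)/C=C(\C)CO | intermediate
26 | (16S,17S)-epoxy alcohol | C[C@H](O[Si](C)(C)C(C)(C)C)CC1=C(C)C=C2C[C@H](C)[C@H](O)[C@H](C)[C@@H]2[C@@H]1/C=C(\C)[C@@H]1O[C@@]1(C)CO | intermediate
27 | (16S,17R)-epoxy aldehyde | C[C@H](O[Si](C)(C)C(C)(C)C)CC1=C(C)C=C2C[C@H](C)[C@H](O)[C@H](C)[C@@H]2[C@@H]1/C=C(\C)[C@@H]1O[C@@]1(C)C=O | intermediate
28 | (18E)-acrylic acid with C2–OTBS and C10–OH | C[C@H](O[Si](C)(C)C(C)(C)C)CC1=C(C)C=C2C[C@H](C)[C@H](O)[C@H](C)[C@@H]2[C@@H]1/C=C(\C)[C@@H]1O[C@@]1(C)/C=C/C(=O)O | intermediate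
29 | C2,C10-dihydroxy acid | C[C@H](O)CC1=C(C)C=C2C[C@H](C)[C@H](O)[C@H](C)[C@@H]2[C@@H]1/C=C(\C)[C@@H]1O[C@@]1(C)/C=C/C(=O)O | intermediate
30 | CNP0214881.1, (9S,11R,12S,13S,14E,16S,17S,18E) in the numbering above | CC(=O)CC1=C(C)C=C2C[C@H](C)C(=O)[C@H](C)[C@@H]2[C@@H]1/C=C(\C)[C@@H]1O[C@@]1(C)/C=C/C(=O)O | target

Total steps: 23. Longest linear sequence: 21 (steps 3–6, then 7–23).

Steps most likely to fail

Step 15. The doubly allylic C6–O bond may ionise or cleave before the boat array is reached, so that C9 recombines at C6 or at the C4 terminus; traces of acid would also move the enol ether double bond into the ring and erase C11. The fallback forms the same bond by ionic allylation, setting out from 20 and returning at 22. Lactone 20 is opened with MeNHOMe·HCl and iPrMgCl to the hydroxy Weinreb amide F1. EtMgBr converts it into the hydroxy ethyl ketone F2, and ClCO2Me with pyridine gives the allylic methyl carbonate F3. Pd(PPh3)4 in THF then ionises the carbonate, and the ketone enolate formed by the released methoxide attacks the CH2 terminus C8 of the π-allyl complex (intramolecular Tsuji–Trost allylation) to give 22. C9 would then be set under substrate control, and C9 epimers may have to be separated.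

Step 7. The unsaturated δ-lactone may be too weak a dienophile, so that the silyloxy diene decays thermally before cycloaddition, and facial discrimination by the C11 methyl may be incomplete. The fallback builds the ring stepwise by anionic chemistry, setting out from 2 and 9 and returning at 10. Alcohol 2 is silylated (TBSCl, imidazole) to the TBS-protected enone F4. Its kinetic lithium enolate (LDA, THF, −78 °C, deprotonation of the methyl ketone) adds to 9 anti to the methyl group, and the lactone enolate so formed closes onto the enone β-carbon C4 (Michael–Michael annulation) to give the keto lactone F5. TBSOTf and Et3N under equilibrating conditions then give the more substituted silyl enol ether 10; a C4 epimer would converge at 14.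

Step 14. Alkylidenation of the hindered bridged lactone may stall, low-valent titanium may cleave the doubly allylic C–O bond reductively, or the Z geometry may erode. The fallback makes the enol ether by alkynol cycloisomerisation, setting out from 18 and returning at 21. The oxidation of step 13 is stopped at lactol 19 (1.1 equiv PhI(OAc)2). Dimethyl (1-diazo-2-oxopropyl)phosphonate with K2CO3 in MeOH (Seyferth–Gilbert homologation, Ohira–Bestmann variant) gives the terminal alkynol F6. Its dianion (n-BuLi, 2.1 equiv, THF, −78 °C) is C-methylated with MeI to the methyl alkynol F7. Ph3PAuNTf2 (cat., CH2Cl2) should then effect 6-exo-dig anti-hydroalkoxylation, which delivers the Z enol ether 21.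

Further compounds
F1 | step 15 | hydroxy Weinreb amide (C6–OH, C10 N-methoxy-N-methylamide) | C[C@H](O[Si](C)(C)C(C)(C)C)CC1=C(C)[C@H](O)C(=C)[C@H]([C@@H](C)C(=O)N(C)OC)[C@@H]1C=C
F2 | step 15 | hydroxy ethyl ketone (C6–OH, C10 ketone bearing C9H2–CH3) | C[C@H](O[Si](C)(C)C(C)(C)C)CC1=C(C)[C@H](O)C(=C)[C@H]([C@@H](C)C(=O)CC)[C@@H]1C=C
F3 | step 15 | allylic methyl carbonate of F2 | C[C@H](O[Si](C)(C)C(C)(C)C)CC1=C(C)[C@H](OC(=O)OC)C(=C)[C@H]([C@@H](C)C(=O)CC)[C@@H]1C=C
F4 | step 7 | (3E,6S)-6-(tert-butyldimethylsilyloxy)-3-methylhept-3-en-2-one | C[C@H](O[Si](C)(C)C(C)(C)C)C/C=C(\C)C(C)=O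
F5 | step 7 | cis-fused keto lactone (C6 ketone; C4 and C5 not controlled) | C[C@H](O[Si](C)(C)C(C)(C)C)CC1C(C)C(=O)C[C@@H]2[C@@H](C)COC(=O)[C@H]12
F6 | step 14 | terminal alkynol (C6–OH, C10≡C9H) | C[C@H](O[Si](C)(C)C(C)(C)C)CC1=C(C)[C@H](O)C(=C)[C@H]([C@@H](C)C#C)[C@@H]1C=C
F7 | step 14 | methyl alkynol (C6–OH, C10≡C9–CH3) | C[C@H](O[Si](C)(C)C(C)(C)C)CC1=C(C)[C@H](O)C(=C)[C@H]([C@@H](C)C#CC)[C@@H]1C=C
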